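## Structural features

The target (28) is a labdane-type bicycle with a pendant lactone. Labdane numbering is used throughout: ring A is C1–C5 plus C10, ring B is C5–C10, C17 is the methyl on C8, C20 the methyl on C10, and C11–C12 link C9 to the lactone carbons C13–C16. Rings A and B are trans-fused at C5–C10; ring B is a 6-hydroxy-7-oxo-8-ene whose C8=C9 bond is tetrasubstituted, and ring A carries the gem-dimethyl group at C4. The side chain ends in a 4-hydroxy-γ-butyrolactone in which C13 is a tertiary carbinol, C14 a methylene, C15 the carbonyl and C16 the O-methylene. Three stereocentres are contiguous: quaternary C10 (R), C5 (R) and C6 (R), with the C6 hydroxyl axial and syn to C20. The fourth, C13 (S), is too far from the ring to be controlled by it. The α-ketol is the fragile part: the axial C6 epimer is the less stable one, and a 6,7-dione would enolise towards C5 to a diosphenol and destroy the ring fusion, so C6 must never be a ketone while C7 is one; the β-hydroxy lactone can also dehydrate to a butenolide. The real difficulties are the absolute configuration of quaternary C10 next to C5, the hindered C8=C9 alkene beside it, and the kinetic axial C6 carbinol. The key step uses the fact that in ring A the C9 substituent on C10 and the C6 substituent on C5 are trans on adjacent carbons lying β and α to C4, a carbonyl in disguise: this is the pattern left by conjugate addition at C10 and enolate trapping at C5 of 3-methylcyclohex-2-enone.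

## Logic of the disconnections

28 to 26. The lactone C15–O bond is cut and the C13/C16 diol is returned to its ketal. A γ-hydroxy acid closes by itself once the diol is free, and the tertiary C13 hydroxyl could only give a four-membered ring, so no regiocontrol is needed. The gain is that the dehydration-prone β-hydroxy lactone exists only in the last flask. The forward step needs acid mild enough to leave C13–OH and the C6 epimer alone.

26 to 25 to 24. No skeletal bond is cut; the C15 acid and the C7 ketone are taken back to carbinols. This puts both carbonyl groups after the last reductive operation. The gain is 24, whose three hydroxyls differ in kind (allylic secondary, unhindered primary, hindered axial secondary). The forward oxidations must respect that order, and C16 must still be masked when C15 is oxidised.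

24 to 22. The two C4 methyl groups are joined by a C–C bond into a spirocyclopropane, and the C15 oxygen regains its benzyl group. A cyclopropane is a gem-dimethyl precursor that is inert to hydride, Swern, Grignard and metathesis conditions, whereas a C4 methylidene would close a five-membered ring in the metathesis. The gain is that both hydrogenolyses fall in one operation at a stage with no carbonyl group. The demand is that the tetrasubstituted C8=C9 alkene and the allylic C7 carbinol survive hydrogen on palladium and platinum.

22 to 21. The C6–H bond is cut, giving the 6-ketone while C7 is still a carbinol. The axial alcohol is the kinetic product of hydride addition to a rigid 6-ketone. A reset by oxidation and reduction of a 6-hydroxy-7-oxo-8-ene would pass through the 6,7-dione and put C5 at risk, so the oxidation levels of C6 and C7 are interchanged instead. The gain is that C6 no longer depends on the aldol. The demand is hydride delivery from the face opposite C20.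

21 to 20. The C8=C9 bond is cut by retro-metathesis. Both alkene partners then sit on adjacent carbons of ring A, held trans. The gain is a monocyclic precursor. The demand is closure of a tetrasubstituted alkene beside quaternary C10.

20 to 18 and 19. The C7–C8 bond is cut. C8, C17 and the methylidene carbon come from a commercial alkenyl nucleophile. The gain is a two-carbonyl electrophile made from the aldol unit. The demand is that the nucleophile chooses the aldehyde over the buried C6 ketone.

18 to 17 to 16. No skeletal bond is cut; C6 and C7 are returned to the hydroxy ester. An ester cannot take up one alkenyl group cleanly, and C6 has to pass through the ketone in any case. The gain is that both C6 epimers of the aldol converge. The demand is a double oxidation without C–C cleavage or epimerisation at C5.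

16 to 15 to 14. The C4–CH2 bonds of the cyclopropane, and before that the C4=CH2 bond, are cut back to the C4 ketone. The ketone is needed only for the key step; converting it at once removes retro-aldol, dehydration and chemoselectivity problems. The gain is that 14, the direct product of the key step, is used unprotected. The demands are a methylenation without base and a cyclopropanation that picks the C4 methylidene over the C9 methylidene.

14 to 9, 10 and 11 (through 12 and 13). The C9–C10 and C5–C6 bonds are cut. This removes the quaternary centre, the C5 centre and the whole C6–C7 unit in one operation. The gain is three simple components, two of them commercial. The demand is catalyst control at C10, alkenyl transfer with the branched regiochemistry, and trapping at C5 anti to the alkenyl group.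

9 to 8 to 5 and 6. The ketal is removed and the C11–C12 bond is cut. The epoxide carbon C12 is the only unsubstituted one, so a propargyl nucleophile must open it there. The gain is a small epoxy alcohol. The demand is opening without touching C13.

5 to 4. The epoxide C–O bonds are cut. A 2-substituted allylic alcohol is a standard substrate for asymmetric epoxidation. The gain is an achiral precursor. The demand is high facial selectivity and survival of the sensitive epoxy alcohol.

4 to 1 and 2. The C14–C15 bond is cut. The allylic methyl of 1 is the latent nucleophile. The gain is two commercial compounds. The demand is C- rather than O-alkylation.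

## Other disconnections considered

Alternative 1: The cut is C5–C10 and C8–C9, so that rings A and B come from an open chain, the trienal A2, by an intramolecular Diels–Alder reaction under a chiral oxazaborolidinium triflimide, giving A1. In its favour: two rings, two C–C bonds and both ring-fusion centres arise in one step. The gem-dimethyl group is already in the tether, so the carbonyl-to-CMe2 problem of the chosen plan does not exist; on this point it is the better plan. C6 and C7 also arrive at the right oxidation level as a differentiated enediol ether. Against it: the dienophile is a β,β-disubstituted enal that must form quaternary C10, and the diene is a bis(silyl enol ether) sharing a flask with an aldehyde and a strong Lewis acid, so Mukaiyama-type addition and silyl transfer would compete with cycloaddition. A1 carries neither the C8=C9 bond nor the side chain. Both would be added afterwards, and C13 would then be set late in a remote acyclic position, whereas the chosen plan sets it early by a reliable epoxidation. On step economy the core is shorter but the end game is longer, so the two plans are of similar length. On C6 the two plans are equal, since both rely on kinetic delivery from the face opposite C20 (protonation here, hydride in the chosen plan).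

Alternative 2: The cut is C1–C10; ring B starts as the hexasubstituted phenol A4, and oxidation by a chiral aryl-λ3-iodane with ipso attack of the Z-vinylsilane at the para carbon gives the dienone A3. In its favour: the C8=C9 bond, the C7 carbonyl, the C6 oxygen, the gem-dimethyl group and the finished lactone are all present before the key step. No metathesis and no late side-chain oxidation are needed; on these points it is better than the chosen plan, and it is more convergent. Against it: A4 is itself a demanding contiguously substituted arene. The stereo-determining event happens at the para carbon, far from the iodane-bound oxygen, and catalytic asymmetric dearomatisation of this kind is best established for ortho attack by oxygen nucleophiles, not for para C–C bond formation to a quaternary centre. After the key step the C1=C2 and C5=C6 bonds must be reduced without touching C8=C9. Hydrogen added anti to C20 would give both the trans fusion and the axial C6 oxygen, which is as good as the chosen plan in principle, but reduction of a tetrasubstituted enol ether inside a cross-conjugated dienone is not secure. The chosen key step has much closer precedent.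

Alternative 3: The cut is C14–C15 and C15–O; the epoxy alcohol A6 is carbonylated with [(salph)Al(THF)2][Co(CO)4] under CO to give A5. In its favour: C15 comes from CO at the end, so the side chain needs no protected C15 oxygen and the three end-game operations of the chosen plan shrink to one; on side-chain step economy it is the better plan. C13 comes from a Sharpless epoxide in both plans, which is a tie. Against it: it says nothing about the decalin, so it complements rather than competes with the chosen key step. The normal course of this catalysis is closure of a β-lactone by the aluminium alkoxide, so the γ-lactone depends on acyl capture by the C16 hydroxyl or on translactonisation. The free hydroxyl can bind the Lewis acid, and a 2,2-disubstituted epoxide can ionise at the tertiary carbon and rearrange. The epoxide would also have to be carried or made late on a substrate with an enone. The chosen plan spends more steps on the lactone but uses only classical operations there.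

Key step: step 5

Assumption: the aldol of step 5 is taken to give mainly the anti (6S) epimer drawn for 14 to 17, and the C7 carbinol of 20 to 24 is carried as both epimers; neither centre is relied on, because C6 passes through a ketone (18) and C7 ends as one (25).

Step 1
Reactants: 1 2-methylprop-2-en-1-ol; 2 benzyl chloromethyl ether
Product: 4 4-(benzyloxy)-2-methylidenebutan-1-ol, via dilithiated methallyl alcohol 3 (not isolated)
Conditions: n-BuLi (2.2 equiv), TMEDA, Et2O–hexane, 0 °C to rt; then 2, THF, −78 to 0 °C; aq. NH4Cl
Reagents that add atoms: none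
Why: Dianion alkylation of a 2-methylallyl alcohol: the oxygen-chelated allyl anion is far more nucleophilic at carbon than the lithium alkoxide is at oxygen, so the chloromethyl ether should be C-alkylated, which installs C15 with its oxygen already protected.

Step 2
Reactants: 4 4-(benzyloxy)-2-methylidenebutan-1-ol
Product: 5 [(2S)-2-[2-(benzyloxy)ethyl]oxiran-2-yl]methanol
Conditions: Ti(OiPr)4 (10 mol %), L-(+)-diisopropyl tartrate (12 mol %), t-BuOOH, 4 Å molecular sieves, CH2Cl2, −20 °C
Reagents that add atoms: tert-butyl hydroperoxide CC(C)(C)OO
Why: Sharpless asymmetric epoxidation of a 2-substituted allylic alcohol; with the L-(+)-tartrate the oxygen is delivered to the face that makes C13 (S), the sense established for 2-alkylallyl alcohols, and catalytic titanium with sieves limits opening of the sensitive epoxy alcohol.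

Step 3
Reactants: 5 [(2S)-2-[2-(benzyloxy)ethyl]oxiran-2-yl]methanol; 6 3-bromoprop-1-yne
Product: 8 (2S)-2-[2-(benzyloxy)ethyl]hex-5-yne-1,2-diol, via allenylmagnesium bromide 7 (not isolated)
Conditions: 6, Mg, HgCl2 (cat.), Et2O, 0 °C; then 5, Et2O, −78 to 0 °C; aq. NH4Cl
Reagents that add atoms: none
Why: Epoxide opening by a propargyl/allenyl Grignard reagent: the reagent reacts through its γ-carbon and attacks the unsubstituted epoxide carbon C12 in an SN2 step that does not touch C13, so the configuration is retained; Payne rearrangement would need attack at the fully substituted carbon and should be slow for the magnesium alkoxide.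

Step 4
Reactants: 8 (2S)-2-[2-(benzyloxy)ethyl]hex-5-yne-1,2-diol
Product: 9 (4S)-4-[2-(benzyloxy)ethyl]-4-(but-3-yn-1-yl)-2,2-dimethyl-1,3-dioxolane
Conditions: Me2C(OMe)2, PPTS (cat.), CH2Cl2, rt
Reagents that add atoms: 2,2-dimethoxypropane COC(C)(C)OC
Why: Acid-catalysed transketalisation (acetonide formation) ties up the C13 and C16 oxygens, so that later only C15 can be raised to the acid level.

Step 5
Reactants: 9 (4S)-4-[2-(benzyloxy)ethyl]-4-(but-3-yn-1-yl)-2,2-dimethyl-1,3-dioxolane; 10 3-methylcyclohex-2-en-1-one; 11 ethyl glyoxylate
Product: 14 ethyl (2S)-2-hydroxy-2-[(1R,2R)-2-methyl-6-oxo-2-{4-[(4S)-4-(2-(benzyloxy)ethyl)-2,2-dimethyl-1,3-dioxolan-4-yl]but-1-en-2-yl}cyclohexyl]acetate, via branched alkenylaluminium 12 (not isolated), via aluminium enolate 13 (not isolated)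
Conditions: iBu2AlH, NiCl2(dppp) (3 mol %), THF, 0 to 22 °C; then 10, Cu(OTf)2 (5 mol %), chiral sulfonate-bearing imidazolinium salt (5 mol %), THF, −78 to −30 °C; then 11 (freshly cracked, 3 equiv), −78 to −40 °C; aq. potassium sodium tartrate
Reagents that add atoms: none
Why: Nickel hydride adds across the terminal alkyne with the bisphosphine dppp steering aluminium to the internal carbon, so 12 is the branched alkenylaluminium. The alkenyl group then passes from aluminium to the NHC-bound copper, which complexes 10, adds at the β-carbon through a trivalent copper species and eliminates reductively to form C9–C10 and the regiodefined enolate 13; this is the known NHC–copper conjugate alkenylation of β-substituted cyclic enones with alkenylaluminium reagents. The chiral carbene ligand selects the enone face and so sets quaternary C10 as (R); the enantiomeric imidazolinium salt would give the opposite configuration at C10. Enolate 13 binds the very electrophilic aldehyde 11 at aluminium and adds through a closed six-membered transition state to form C5–C6, and the fixed enolate geometry makes the anti aldol (6S) the expected epimer, which is not relied on because C6 is oxidised in step 9. C5 is set by the neighbouring C10: the aldehyde should approach anti to the larger alkenyl substituent, giving the trans 2,3-relationship that becomes the trans ring fusion. No ring is closed. The step needs alkenyl and not isobutyl transfer (sp2 groups pass from aluminium to copper faster), 1,4- and not 1,2-addition (copper catalysis at low temperature) and trapping at C5 and not C3 (the enolate is formed regiospecifically and is used before it can equilibrate). The acetonide and the benzyl ether are inert to the aluminium species in THF.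

Step 6
Reactants: 14 anti-aldol keto ester (ring A C4 ketone)
Product: 15 ethyl (2S)-2-hydroxy-2-[(1R,2R)-2-methyl-6-methylidene-2-{4-[(4S)-4-(2-(benzyloxy)ethyl)-2,2-dimethyl-1,3-dioxolan-4-yl]but-1-en-2-yl}cyclohexyl]acetate
Conditions: Zn, CH2Br2, TiCl4, THF–CH2Cl2, 0 °C to rt
Reagents that add atoms: dibromomethane BrCBr
Why: Lombardo methylenation: the non-basic zinc/titanium methylene reagent olefinates the hindered, enolisable C4 ketone without retro-aldol cleavage, epimerisation at C5 or attack on the ester, and it tolerates the free hydroxyl; removing the carbonyl at once also removes the β-hydroxy ketone liability.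

Step 7
Reactants: 15 C4-methylidene hydroxy ester
Product: 16 ethyl (2S)-2-hydroxy-2-[(4R,5R)-5-methyl-5-{4-[(4S)-4-(2-(benzyloxy)ethyl)-2,2-dimethyl-1,3-dioxolan-4-yl]but-1-en-2-yl}spiro[2.5]octan-4-yl]acetate
Conditions: Et2Zn (2.2 equiv), CH2I2 (2.2 equiv), CH2Cl2, −10 to 0 °C
Reagents that add atoms: diiodomethane ICI
Why: Hydroxyl-directed Simmons–Smith (Furukawa) cyclopropanation: the zinc alkoxide at C6 should deliver the carbenoid to the homoallylic C4 methylidene, while the C9 methylidene is one bond further away and shielded by quaternary C10; the spiro carbon is not a stereocentre.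

Step 8
Reactants: 16 spirocyclopropane hydroxy ester
Product: 17 (1S)-1-[(4R,5R)-5-methyl-5-{4-[(4S)-4-(2-(benzyloxy)ethyl)-2,2-dimethyl-1,3-dioxolan-4-yl]but-1-en-2-yl}spiro[2.5]octan-4-yl]ethane-1,2-diol
Conditions: LiAlH4, THF, 0 °C
Reagents that add atoms: none
Why: Hydride reduction of the α-hydroxy ester to the 1,2-diol; alkene, cyclopropane, acetonide and benzyl ether are inert to LiAlH4.

Step 9
Reactants: 17 C6,C7-diol
Product: 18 2-[(4R,5R)-5-methyl-5-{4-[(4S)-4-(2-(benzyloxy)ethyl)-2,2-dimethyl-1,3-dioxolan-4-yl]but-1-en-2-yl}spiro[2.5]octan-4-yl]-2-oxoacetaldehyde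
Conditions: (COCl)2, DMSO, CH2Cl2, −78 °C; Et3N, −78 to −20 °C; used crude
Reagents that add atoms: none
Why: Double Swern oxidation of a 1,2-diol gives the α-keto aldehyde without C–C cleavage and erases the C6 carbinol on purpose; C5 lies between two fully substituted carbons and should be too shielded for the amine to epimerise it at low temperature.

Step 10
Reactants: 18 α-keto aldehyde; 19 isopropenylmagnesium bromide
Product: 20 2-hydroxy-3-methyl-1-[(4R,5R)-5-methyl-5-{4-[(4S)-4-(2-(benzyloxy)ethyl)-2,2-dimethyl-1,3-dioxolan-4-yl]but-1-en-2-yl}spiro[2.5]octan-4-yl]but-3-en-1-one (both C7 epimers)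
Conditions: 19 (1.1 equiv), THF, −78 °C; aq. NH4Cl; used without delay
Reagents that add atoms: none
Why: Chemoselective Grignard addition: the aldehyde is far more electrophilic than the C6 ketone, which is buried between C4 and C10, so one equivalent of the alkenyl nucleophile should give the C7 carbinol; both epimers are used because C7 ends as a carbonyl.

Step 11
Reactants: 20 acyclic acyloin diene
Product: 21 (5R,10R)-bicyclic acyloin: ring B 6-oxo-7-hydroxy-8-ene with C17 methyl on C8; ring A with C4 spirocyclopropane and C20 methyl; C9 chain CH2CH2-[(4S)-4-(2-(benzyloxy)ethyl)-2,2-dimethyl-1,3-dioxolan-4-yl]; both C7 epimers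
Conditions: second-generation Hoveyda–Grubbs catalyst RuCl2(H2IMes)(=CH-C6H4-2-OiPr) (15 mol %), 2,6-dichloro-1,4-benzoquinone (30 mol %), toluene, 80–100 °C, argon sparge
Reagents that add atoms: none
Why: Ring-closing metathesis of two 1,1-disubstituted alkenes held on adjacent trans positions of ring A closes ring B as a tetrasubstituted cyclohexene; the free allylic hydroxyl assists carbene loading, the quinone suppresses isomerisation by ruthenium hydrides and loss of ethylene drives the reaction. The trans ring fusion is inherited from C5 and C10 and is also the more stable arrangement for a 6-ketone.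

Step 12
Reactants: 21 bicyclic acyloin
Product: 22 (5R,6R,10R)-bicyclic 6,7-diol: C6 hydroxyl axial and syn to C20; C7 carbinol as both epimers; C8=C9 alkene; C4 spirocyclopropane; side chain as in 21
Conditions: NaBH4, MeOH, −20 °C
Reagents that add atoms: none
Why: Borohydride reduction of a rigid trans-decalin ketone: hydride should attack C6 from the face opposite the axial C20 methyl and the cyclopropane, giving the axial (6R) alcohol; because C7 is a carbinol at this point, no 6,7-dione or diosphenol can form.

Step 13
Reactants: 22 bicyclic 6,7-diol benzyl ether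
Product: 24 (5R,6R,10R)-4,4-dimethyl bicyclic triol: C6 axial hydroxyl; C7 carbinol (both epimers); C15 primary alcohol; C13/C16 acetonide (13S), via debenzylated spirocyclopropane triol 23 (not isolated)
Conditions: H2 (1 atm), Pd/C, EtOAc, rt; filter; then H2 (3 atm), PtO2, glacial AcOH, rt
Reagents that add atoms: none
Why: Hydrogenolysis of the benzyl ether on palladium, then Adams-type hydrogenolysis of the spirocyclopropane, which cleaves the unhindered CH2–CH2 bond and leaves the gem-dimethyl group; the tetrasubstituted C8=C9 alkene beside quaternary C10 should not reach the metal surface, and no carbonyl group is present at this stage.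

Step 14
Reactants: 24 4,4-dimethyl bicyclic triol
Product: 25 (5R,6R,10R)-6-hydroxy-7-oxo-8-ene with C15 primary alcohol and C13/C16 acetonide (13S)
Conditions: MnO2 (activated, excess), CH2Cl2, rt
Reagents that add atoms: none
Why: Allylic alcohol oxidation with MnO2 touches only the C7 carbinol and leaves the axial C6 hydroxyl and the primary C15 alcohol; the two C7 epimers converge to one enone.

Step 15
Reactants: 25 hydroxy enone alcohol
Product: 26 (5R,6R,10R)-6-hydroxy-7-oxo-8-ene C15 carboxylic acid with C13/C16 acetonide (13S)
Conditions: TEMPO (20 mol %), PhI(OAc)2 (2.5 equiv), MeCN–H2O (1:1), rt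
Reagents that add atoms: water O
Why: Oxoammonium oxidation (TEMPO with PhI(OAc)2 in aqueous acetonitrile) takes the unhindered primary alcohol through the aldehyde hydrate to the acid; the hindered axial α-ketol hydroxyl is not expected to react, and C16 is still masked in the acetonide.

Step 16
Reactants: 26 acetonide acid
Product: 28 (1R,4aR,8aR)-1-hydroxy-4-{2-[(3S)-3-hydroxy-5-oxooxolan-3-yl]ethyl}-3,4a,8,8-tetramethyl-4a,5,6,7,8,8a-hexahydronaphthalen-2(1H)-one, via dihydroxy acid 27 (not isolated)
Conditions: AcOH–H2O (4:1), 40 °C
Reagents that add atoms: none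
Why: Mild acid hydrolysis of the acetonide frees the C13/C16 diol, and the γ-hydroxy acid lactonises spontaneously through the primary C16 hydroxyl (five-membered ring; the tertiary hydroxyl could only give a β-lactone); the conditions should be too mild to dehydrate the tertiary alcohol or enolise C6.

Compound list

1 | 2-methylprop-2-en-1-ol | CC(=C)CO | starting material
2 | benzyl chloromethyl ether | ClCOCc1ccccc1 | starting material
3 | lithium 2-(lithiomethyl)prop-2-en-1-olate | [Li]CC(=C)CO[Li] | intermediate (not isolated)
4 | 4-(benzyloxy)-2-methylidenebutan-1-ol | C=C(CO)CCOCc1ccccc1 | intermediate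
5 | [(2S)-2-[2-(benzyloxy)ethyl]oxiran-2-yl]methanol | OC[C@@]1(CCOCc2ccccc2)CO1 | intermediate
6 | 3-bromoprop-1-yne | C#CCBr | starting material
7 | allenylmagnesium bromide | C=C=C[Mg]Br | intermediate (not isolated)
8 | (2S)-2-[2-(benzyloxy)ethyl]hex-5-yne-1,2-diol | C#CCC[C@@](O)(CO)CCOCc1ccccc1 | intermediate
9 | (4S)-4-[2-(benzyloxy)ethyl]-4-(but-3-yn-1-yl)-2,2-dimethyl-1,3-dioxolane | C#CCC[C@@]1(CCOCc2ccccc2)OC(C)(C)OC1 | intermediate
10 | 3-methylcyclohex-2-en-1-one | CC1=CC(=O)CCC1 | starting material
11 | ethyl glyoxylate | CCOC(=O)C=O | starting material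
12 | {4-[(4S)-4-[2-(benzyloxy)ethyl]-2,2-dimethyl-1,3-dioxolan-4-yl]but-1-en-2-yl}bis(2-methylpropyl)aluminium | C=C([Al](CC(C)C)CC(C)C)CC[C@@]1(CCOCc2ccccc2)OC(C)(C)OC1 | intermediate (not isolated)
13 | diisobutylaluminium enolate of the (3R)-3-methyl-3-alkenylcyclohexanone (C4=C5 enolate, side chain (13S)) | C=C(CC[C@@]1(CCOCc2ccccc2)OC(C)(C)OC1)[C@]1(C)CCCC(O[Al](CC(C)C)CC(C)C)=C1 | intermediate (not isolated)
14 | ethyl (2S)-2-hydroxy-2-[(1R,2R)-2-methyl-6-oxo-2-{4-[(4S)-4-(2-(benzyloxy)ethyl)-2,2-dimethyl-1,3-dioxolan-4-yl]but-1-en-2-yl}cyclohexyl]acetate | C=C(CC[C@@]1(CCOCc2ccccc2)OC(C)(C)OC1)[C@]1(C)CCCC(=O)[C@H]1[C@H](O)C(=O)OCC | intermediate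
15 | ethyl (2S)-2-hydroxy-2-[(1R,2R)-2-methyl-6-methylidene-2-{4-[(4S)-4-(2-(benzyloxy)ethyl)-2,2-dimethyl-1,3-dioxolan-4-yl]but-1-en-2-yl}cyclohexyl]acetate | C=C(CC[C@@]1(CCOCc2ccccc2)OC(C)(C)OC1)[C@]1(C)CCCC(=C)[C@H]1[C@H](O)C(=O)OCC | intermediate
16 | ethyl (2S)-2-hydroxy-2-[(4R,5R)-5-methyl-5-{4-[(4S)-4-(2-(benzyloxy)ethyl)-2,2-dimethyl-1,3-dioxolan-4-yl]but-1-en-2-yl}spiro[2.5]octan-4-yl]acetate | C=C(CC[C@@]1(CCOCc2ccccc2)OC(C)(C)OC1)[C@]1(C)CCCC2(CC2)[C@H]1[C@H](O)C(=O)OCC | intermediate
17 | (1S)-1-[(4R,5R)-5-methyl-5-{4-[(4S)-4-(2-(benzyloxy)ethyl)-2,2-dimethyl-1,3-dioxolan-4-yl]but-1-en-2-yl}spiro[2.5]octan-4-yl]ethane-1,2-diol | C=C(CC[C@@]1(CCOCc2ccccc2)OC(C)(C)OC1)[C@]1(C)CCCC2(CC2)[C@H]1[C@H](O)CO | intermediate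
18 | 2-[(4R,5R)-5-methyl-5-{4-[(4S)-4-(2-(benzyloxy)ethyl)-2,2-dimethyl-1,3-dioxolan-4-yl]but-1-en-2-yl}spiro[2.5]octan-4-yl]-2-oxoacetaldehyde | C=C(CC[C@@]1(CCOCc2ccccc2)OC(C)(C)OC1)[C@]1(C)CCCC2(CC2)[C@H]1C(=O)C=O | intermediate
19 | isopropenylmagnesium bromide | CC(=C)[Mg]Br | starting material
20 | 2-hydroxy-3-methyl-1-[(4R,5R)-5-methyl-5-{4-[(4S)-4-(2-(benzyloxy)ethyl)-2,2-dimethyl-1,3-dioxolan-4-yl]but-1-en-2-yl}spiro[2.5]octan-4-yl]but-3-en-1-one, both C7 epimers | C=C(CC[C@@]1(CCOCc2ccccc2)OC(C)(C)OC1)[C@]1(C)CCCC2(CC2)[C@H]1C(=O)C(O)C(C)=C | intermediate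
21 | (5R,10R,13S)-bicyclic acyloin: 6-oxo-7-hydroxy-8-ene, C4 spirocyclopropane, 15-O-benzyl, 13,16-acetonide, both C7 epimers | CC1=C(CC[C@@]2(CCOCc3ccccc3)OC(C)(C)OC2)[C@]2(C)CCCC3(CC3)[C@H]2C(=O)C1O | intermediate
22 | (5R,6R,10R,13S)-bicyclic 6,7-diol: axial 6-OH, 8-ene, C4 spirocyclopropane, 15-O-benzyl, 13,16-acetonide, both C7 epimers | CC1=C(CC[C@@]2(CCOCc3ccccc3)OC(C)(C)OC2)[C@]2(C)CCCC3(CC3)[C@H]2[C@@H](O)C1O | intermediate
23 | (5R,6R,10R,13S)-spirocyclopropane 6,7,15-triol, 13,16-acetonide, both C7 epimers | CC1=C(CC[C@@]2(CCO)OC(C)(C)OC2)[C@]2(C)CCCC3(CC3)[C@H]2[C@@H](O)C1O | intermediate (not isolated)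
24 | (5R,6R,10R,13S)-4,4-dimethyl 6,7,15-triol, 8-ene, 13,16-acetonide, both C7 epimers | CC1=C(CC[C@@]2(CCO)OC(C)(C)OC2)[C@]2(C)CCCC(C)(C)[C@H]2[C@@H](O)C1O | intermediate
25 | (5R,6R,10R,13S)-6,15-dihydroxy-7-oxo-8-ene, 13,16-acetonide | CC1=C(CC[C@@]2(CCO)OC(C)(C)OC2)[C@]2(C)CCCC(C)(C)[C@H]2[C@@H](O)C1=O | intermediate
26 | (5R,6R,10R,13S)-6-hydroxy-7-oxo-8-en-15-oic acid, 13,16-acetonide | CC1=C(CC[C@@]2(CC(=O)O)OC(C)(C)OC2)[C@]2(C)CCCC(C)(C)[C@H]2[C@@H](O)C1=O | intermediate
27 | (5R,6R,10R,13S)-6,13,16-trihydroxy-7-oxo-8-en-15-oic acid | CC1=C(CC[C@@](O)(CO)CC(=O)O)[C@]2(C)CCCC(C)(C)[C@H]2[C@@H](O)C1=O | intermediate (not isolated)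
28 | (1R,4aR,8aR)-1-hydroxy-4-{2-[(3S)-3-hydroxy-5-oxooxolan-3-yl]ethyl}-3,4a,8,8-tetramethyl-4a,5,6,7,8,8a-hexahydronaphthalen-2(1H)-one | CC1=C(CC[C@@]2(O)COC(=O)C2)[C@]2(C)CCCC(C)(C)[C@H]2[C@@H](O)C1=O | target

Total step count: 16. Longest linear sequence: 16 steps, from 1 to 28; 2, 6, 10, 11 and 19 enter as purchased compounds.

Least certain steps

Step 5 (key step). Capture of the hindered aluminium enolate may be slow or unselective, with proton transfer and oligomerisation of the aldehyde competing. Facial selectivity at C5 may also be imperfect, because the enolate is a weak nucleophile and the attacked carbon sits next to the new quaternary centre. The fallback sets out from 9 and 10 and returns at 14. The conjugate addition is run as before, but enolate 13 is quenched with trimethylsilyl triflate and the trimethylsilyl enol ether F1 is isolated. A Mukaiyama aldol addition of F1 to 11 with BF3·OEt2 in CH2Cl2 at −78 °C then forms C5–C6 through an open transition state and gives 14; either C6 epimer serves, since both converge at 18.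

Step 7. The C9 methylidene may be cyclopropanated as well as, or instead of, the C4 methylidene if hydroxyl direction is weaker than assumed. The fallback sets out from 15 and returns at 16. N-Bromosuccinimide (NaHCO3, CH2Cl2, 0 °C) should join the C6 hydroxyl and the C9 methylidene in a 5-exo bromoetherification to the bromo ether F2; the C4 methylidene has no comparable ring closure open to it. The one remaining alkene is cyclopropanated with Et2Zn and CH2I2 to the spirocyclopropane bromo ether F3. Zinc dust with NH4Cl in ethanol then opens the β-bromo ether reductively and returns the C9 methylidene and the C6 hydroxyl in 16.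

Step 10. The carbonyl may shift from C6 to C7 through the enediol during work-up or chromatography (ketol transposition, driven by conjugation with the isopropenyl group), or a second addition may occur at C6. The fallback sets out from 18 and returns at 22. The magnesium alkoxide is silylated in the same flask with chlorotriethylsilane to the triethylsilyl ether F4, which cannot transpose. Ring-closing metathesis gives the bicyclic silyl ether F5, and NaBH4 reduction followed by Bu4NF gives 22.

Step 11. The ruthenium carbene may fail to load onto either 1,1-disubstituted alkene, or closure of the tetrasubstituted alkene beside C10 may be so slow that catalyst decay and allylic alcohol isomerisation take over. The fallback is a relay metathesis that sets out from 18 and returns at 21. 1,3-Dibromobut-2-ene is O-allylated with allyl alcohol (NaH, THF) to 1-(allyloxy)-3-bromobut-2-ene F6. Its alkenyllithium (t-BuLi, −78 °C) is added to 18 to give the relay acyloin F7. The catalyst then loads on the terminal allyl group, expels 2,5-dihydrofuran and is delivered as the fully substituted carbene at C8, from which closure onto the C9 methylidene gives 21.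

Step 13. The allylic C7–O bond may be cleaved, the C8=C9 double bond may migrate on the metal surface, or the cyclopropane next to the hindered C5 may open incompletely. The fallback makes the gem-dimethyl group by radical hydromethylation before ring B exists; it sets out from 15 and returns at 24. The bromo ether F2, made from 15 as in the fallback for step 7, is treated with Fe(acac)3, PhSiH3 and a formaldehyde N-sulfonylhydrazone and then warmed in methanol. This adds hydrogen to the methylidene carbon and a methyl group to C4 (Markovnikov hydrogen-atom transfer) and gives the gem-dimethyl bromo ether F8. Zinc reopens it to the gem-dimethyl hydroxy ester F9. The operations of steps 8 to 12 then give in turn the diol F10, the keto aldehyde F11, the acyloin F12, the bicyclic acyloin F13 and the bicyclic diol benzyl ether F14. Hydrogenolysis of the benzyl ether of F14 on Pd/C alone gives 24.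

Further compounds

F1 | step 5 | trimethylsilyl enol ether of the (3R)-3-methyl-3-alkenylcyclohexanone, side chain (13S) | C=C(CC[C@@]1(CCOCc2ccccc2)OC(C)(C)OC1)[C@]1(C)CCCC(O[Si](C)(C)C)=C1
F2 | step 7 | (5R,6S,10R,13S)-bromo ether: tetrahydrofuran from O6 to C9 with bromomethyl on C9, C4 methylidene, ethyl ester | BrCC1(CC[C@@]2(CCOCc3ccccc3)OC(C)(C)OC2)O[C@H](C(=O)OCC)[C@@H]2C(=C)CCC[C@@]12C
F3 | step 7 | (5R,6S,10R,13S)-spirocyclopropane bromo ether | BrCC1(CC[C@@]2(CCOCc3ccccc3)OC(C)(C)OC2)O[C@H](C(=O)OCC)[C@@H]2C3(CC3)CCC[C@@]12C
F4 | step 10 | C7 triethylsilyl ether of acyloin 20 | C=C(CC[C@@]1(CCOCc2ccccc2)OC(C)(C)OC1)[C@]1(C)CCCC2(CC2)[C@H]1C(=O)C(O[Si](CC)(CC)CC)C(C)=C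
F5 | step 10 | C7 triethylsilyl ether of bicyclic acyloin 21 | CC1=C(CC[C@@]2(CCOCc3ccccc3)OC(C)(C)OC2)[C@]2(C)CCCC3(CC3)[C@H]2C(=O)C1O[Si](CC)(CC)CC
F6 | step 11 | 1-(allyloxy)-3-bromobut-2-ene | C=CCOCC=C(C)Br
F7 | step 11 | relay acyloin: analogue of 20 with an allyloxymethyl group on the terminal alkene carbon | C=C(CC[C@@]1(CCOCc2ccccc2)OC(C)(C)OC1)[C@]1(C)CCCC2(CC2)[C@H]1C(=O)C(O)C(C)=CCOCC=C
F8 | step 13 | (5R,6S,10R,13S)-4,4-dimethyl bromo ether | BrCC1(CC[C@@]2(CCOCc3ccccc3)OC(C)(C)OC2)O[C@H](C(=O)OCC)[C@@H]2C(C)(C)CCC[C@@]12C
F9 | step 13 | ethyl (2S)-2-hydroxy-2-[(1R,6R)-2,2,6-trimethyl-6-alkenylcyclohexyl]acetate, gem-dimethyl analogue of 16 | C=C(CC[C@@]1(CCOCc2ccccc2)OC(C)(C)OC1)[C@]1(C)CCCC(C)(C)[C@H]1[C@H](O)C(=O)OCC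
F10 | step 13 | gem-dimethyl analogue of diol 17 | C=C(CC[C@@]1(CCOCc2ccccc2)OC(C)(C)OC1)[C@]1(C)CCCC(C)(C)[C@H]1[C@H](O)CO
F11 | step 13 | gem-dimethyl analogue of keto aldehyde 18 | C=C(CC[C@@]1(CCOCc2ccccc2)OC(C)(C)OC1)[C@]1(C)CCCC(C)(C)[C@H]1C(=O)C=O
F12 | step 13 | gem-dimethyl analogue of acyloin 20, both C7 epimers | C=C(CC[C@@]1(CCOCc2ccccc2)OC(C)(C)OC1)[C@]1(C)CCCC(C)(C)[C@H]1C(=O)C(O)C(C)=C
F13 | step 13 | gem-dimethyl analogue of bicyclic acyloin 21, both C7 epimers | CC1=C(CC[C@@]2(CCOCc3ccccc3)OC(C)(C)OC2)[C@]2(C)CCCC(C)(C)[C@H]2C(=O)C1O
F14 | step 13 | gem-dimethyl analogue of bicyclic diol 22, both C7 epimers | CC1=C(CC[C@@]2(CCOCc3ccccc3)OC(C)(C)OC2)[C@]2(C)CCCC(C)(C)[C@H]2[C@@H](O)C1O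
A1 | alternative 1 | trans-fused bicyclic aldehyde with 6-O-TBS/7-O-TMS enediol ether, C8 methyl and C9 formyl | C[C@H]1[C@@H](C=O)[C@]2(C)CCCC(C)(C)[C@H]2C(O[Si](C)(C)C(C)(C)C)=C1O[Si](C)(C)C
A2 | alternative 1 | open-chain (E)-enal tethered to the 2,3-bis(silyloxy)diene | O=C/C=C(\C)CCCC(C)(C)/C=C(\O[Si](C)(C)C(C)(C)C)/C(O[Si](C)(C)C)=C/C
A3 | alternative 2 | bicyclic cross-conjugated dienone with 6-O-benzyl and 13-O-TBS lactone | CC1=C(CC[C@@]2(O[Si](C)(C)C(C)(C)C)COC(=O)C2)[C@]2(C)C=CCC(C)(C)C2=C(OCc3ccccc3)C1=O
A4 | alternative 2 | hexasubstituted phenol carrying the Z-vinylsilane tether and the 13-O-TBS lactone | Cc1c(O)c(OCc2ccccc2)c(C(C)(C)C/C=C\[Si](C)(C)C)c(C)c1CC[C@@]1(O[Si](C)(C)C(C)(C)C)COC(=O)C1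
A5 | alternative 3 | 6-O-TBS ether of 28 | CC1=C(CC[C@@]2(O)COC(=O)C2)[C@]2(C)CCCC(C)(C)[C@H]2[C@@H](O[Si](C)(C)C(C)(C)C)C1=O
A6 | alternative 3 | 6-O-TBS decalin enone carrying the (2R)-2-(hydroxymethyl)oxiran-2-yl side-chain terminus | CC1=C(CC[C@@]2(CO)CO2)[C@]2(C)CCCC(C)(C)[C@H]2[C@@H](O[Si](C)(C)C(C)(C)C)C1=O
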